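The route rests on the aryl ether bond O1–C8a of the dihydropyran ring. Its precursor is an open-chain tertiary alcohol, the future C2 carbinol, whose C3 stereocentre comes from an Evans alkylation and whose benzene ring carries bromine at C8 and C6 and the only ring hydrogen at C8a. One operation with an amide base converts C8–Br and C8a–H into a C8–C8a aryne, lets the tethered C2 alkoxide add at C8a to close the pyran ring, and leaves C8 as the C–H of the target (cine-substitution). The step exploits the unsubstituted C8 next to the C7 methoxy group; the surviving C6 bromine then places the chalcone ketone without ambiguity.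

Key step: step 8

Remark: compounds 1, 5, 6, 17 and 19 are taken as catalogue chemicals; the locants O1, C2 to C8a are those of the chromane ring of the target.

Step 1
Reactants: 1 3,5-dibromo-2-hydroxy-4-methoxybenzaldehyde
Product: 2 3,5-dibromo-4-methoxy-2-(methoxymethoxy)benzaldehyde
Conditions: MOMCl, i-Pr2NEt, CH2Cl2, 0 °C → rt
Reagents that add atoms: chloromethyl methyl ether, COCCl
Why: O-alkylation of the acidic, chelated phenol (Williamson type) installs an acetal that tolerates the later enolate, Grignard, lithium amide and aryllithium steps and falls together with the B-ring acetals at the end.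

Step 2
Reactants: 2 3,5-dibromo-4-methoxy-2-(methoxymethoxy)benzaldehyde
Product: 3 [3,5-dibromo-4-methoxy-2-(methoxymethoxy)phenyl]methanol
Conditions: NaBH4, MeOH, 0 °C
Reagents that add atoms: none
Why: Chemoselective hydride reduction of the aldehyde; aryl bromides and the MOM acetal are inert to NaBH4.

Step 3
Reactants: 3 [3,5-dibromo-4-methoxy-2-(methoxymethoxy)phenyl]methanol
Product: 4 1,3-dibromo-5-(bromomethyl)-2-methoxy-4-(methoxymethoxy)benzene
Conditions: CBr4, PPh3, CH2Cl2, 0 °C
Reagents that add atoms: carbon tetrabromide, BrC(Br)(Br)Br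
Why: Appel bromination converts the benzylic alcohol into the bromide under neutral conditions that spare the acid-labile MOM ether.

Step 4
Reactants: 5 5-methylhex-4-enoic acid; 6 (4S)-4-benzyl-1,3-oxazolidin-2-one
Product: 8 (4S)-4-benzyl-3-(5-methylhex-4-enoyl)-1,3-oxazolidin-2-one, via mixed pivalic anhydride 7 (not isolated)
Conditions: t-BuCOCl, Et3N, THF, −20 °C; then 6, LiCl, −20 °C → rt
Reagents that add atoms: none
Why: N-acylation of the oxazolidinone through the mixed anhydride, which is attacked at its less hindered acyl group under LiCl/Et3N activation.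

Step 5
Reactants: 8 (4S)-4-benzyl-3-(5-methylhex-4-enoyl)-1,3-oxazolidin-2-one; 4 1,3-dibromo-5-(bromomethyl)-2-methoxy-4-(methoxymethoxy)benzene
Product: 10 (4S)-4-benzyl-3-[(2R)-2-{[3,5-dibromo-4-methoxy-2-(methoxymethoxy)phenyl]methyl}-5-methylhex-4-enoyl]-1,3-oxazolidin-2-one, via sodium Z-enolate 9 (not isolated)
Conditions: NaN(SiMe3)2, THF, −78 °C; then 4, −78 → −40 °C
Reagents that add atoms: none
Why: Evans asymmetric alkylation: the chelated sodium Z-enolate 9 is alkylated by the benzylic bromide on the face opposite the C4 benzyl group of the auxiliary, which should set the new stereocentre (the later C3) as R.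

Step 6
Reactants: 10 (4S)-4-benzyl-3-[(2R)-2-{[3,5-dibromo-4-methoxy-2-(methoxymethoxy)phenyl]methyl}-5-methylhex-4-enoyl]-1,3-oxazolidin-2-one
Product: 11 methyl (2R)-2-{[3,5-dibromo-4-methoxy-2-(methoxymethoxy)phenyl]methyl}-5-methylhex-4-enoate
Conditions: MeMgBr (1.5 equiv) in MeOH (gives MeOMgBr), CH2Cl2, 0 °C → rt
Reagents that add atoms: methanol, CO
Why: Transesterification with methoxymagnesium bromide attacks the exocyclic imide carbonyl even of α-branched imides and is too weakly basic to epimerise the α-centre, so the R configuration should be kept and the auxiliary released intact.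

Step 7
Reactants: 11 methyl (2R)-2-{[3,5-dibromo-4-methoxy-2-(methoxymethoxy)phenyl]methyl}-5-methylhex-4-enoate
Product: 13 (3R)-3-{[3,5-dibromo-4-methoxy-2-(methoxymethoxy)phenyl]methyl}-2,6-dimethylhept-5-en-2-ol, via methyl ketone 12 (not isolated)
Conditions: MeMgBr (3.5 equiv), THF, −20 °C → rt
Reagents that add atoms: methylmagnesium bromide, C[Mg]Br
Why: Double Grignard addition to the ester: the ketone 12 reacts with MeMgBr faster than it enolises, so the neighbouring stereocentre should be kept, and aryl bromides do not exchange with a methyl Grignard reagent.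

Step 8
Reactants: 13 (3R)-3-{[3,5-dibromo-4-methoxy-2-(methoxymethoxy)phenyl]methyl}-2,6-dimethylhept-5-en-2-ol
Product: 16 (3R)-6-bromo-7-methoxy-5-(methoxymethoxy)-2,2-dimethyl-3-(3-methylbut-2-en-1-yl)-3,4-dihydro-2H-chromene, via aryne lithium alkoxide 14 (not isolated), via 8-lithiochromane 15 (not isolated)
Conditions: lithium 2,2,6,6-tetramethylpiperidide (3.5 equiv), THF (0.02 M), −78 → −20 °C; NH4Cl (aq), −78 °C
Reagents that add atoms: none
Why: Aryne ring closure with cine-substitution: after forming the lithium alkoxide the amide base removes the only ring proton, C8a–H, which the ortho bromine at C8 acidifies, and loss of LiBr gives the C8–C8a aryne 14. The tethered C2 alkoxide adds in the ring plane to C8a, and the resulting C8 carbanion 15, held between the C7 methoxy group and the new ether oxygen, is protonated on work-up, so that oxygen enters at C8a while C8 ends as C–H. The closest known reaction types are the ring closure of a tethered heteroatom nucleophile onto an aryne generated by dehydrohalogenation and the addition of tert-alkoxides to arynes. The dihydropyran ring closes in the 6-exo-dig mode on the in-plane aryne π bond; attack at C8 would need a meta-bridged seven-membered ring and is excluded, and the usual preference of 3-alkoxyarynes for attack meta to the alkoxy group points the same way. No stereocentre is formed, and C3, which bears no acidic hydrogen, should keep its R configuration. The step needs the C6 bromine to survive, which is secured because it has no ortho hydrogen and a lithium amide does not exchange with aryl bromides, and it needs the alkoxide to outrun the base at the aryne, which the six-membered intramolecular delivery and the bulk of the amide secure.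

Step 9
Reactants: 17 2,4-dihydroxybenzaldehyde
Product: 18 2,4-bis(methoxymethoxy)benzaldehyde
Conditions: MOMCl, i-Pr2NEt, CH2Cl2, 0 °C → reflux
Reagents that add atoms: chloromethyl methyl ether, COCCl
Why: Double O-alkylation of both phenols (Williamson type) gives acetals that survive the olefination and the aryllithium addition.

Step 10
Reactants: 18 2,4-bis(methoxymethoxy)benzaldehyde; 19 diethyl {2-[methoxy(methyl)amino]-2-oxoethyl}phosphonate
Product: 20 (2E)-3-[2,4-bis(methoxymethoxy)phenyl]-N-methoxy-N-methylprop-2-enamide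
Conditions: LiCl, DBU, MeCN, rt
Reagents that add atoms: none
Why: Horner–Wadsworth–Emmons olefination with a stabilised phosphonate under mild LiCl/amine conditions should give the E-configured unsaturated Weinreb amide.

Step 11
Reactants: 16 (3R)-6-bromo-7-methoxy-5-(methoxymethoxy)-2,2-dimethyl-3-(3-methylbut-2-en-1-yl)-3,4-dihydro-2H-chromene; 20 (2E)-3-[2,4-bis(methoxymethoxy)phenyl]-N-methoxy-N-methylprop-2-enamide
Product: 22 (2E)-3-[2,4-bis(methoxymethoxy)phenyl]-1-[(3R)-7-methoxy-5-(methoxymethoxy)-2,2-dimethyl-3-(3-methylbut-2-en-1-yl)-3,4-dihydro-2H-chromen-6-yl]prop-2-en-1-one, via 6-lithiochromane 21 (not isolated)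
Conditions: n-BuLi, THF, −78 °C; then 20, −78 → −20 °C; NH4Cl (aq)
Reagents that add atoms: none
Why: Bromine–lithium exchange is faster than any deprotonation and fixes the nucleophilic site at C6, and the aryllithium adds 1,2 to the amide to give a chelated tetrahedral adduct that releases the enone only on work-up (Weinreb ketone synthesis), with the E-alkene and C3 untouched.

Step 12
Reactants: 22 (2E)-3-[2,4-bis(methoxymethoxy)phenyl]-1-[(3R)-7-methoxy-5-(methoxymethoxy)-2,2-dimethyl-3-(3-methylbut-2-en-1-yl)-3,4-dihydro-2H-chromen-6-yl]prop-2-en-1-one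
Product: 23 (2E)-3-(2,4-dihydroxyphenyl)-1-[(3R)-5-hydroxy-7-methoxy-2,2-dimethyl-3-(3-methylbut-2-en-1-yl)-3,4-dihydro-2H-chromen-6-yl]prop-2-en-1-one
Conditions: HCl (3 M aq), MeOH, rt → 40 °C, dark
Reagents that add atoms: none
Why: Acid-catalysed acetal exchange with methanol removes the three MOM groups, the one at C5 fastest because of chelation to the ketone, without touching C3 or the E-alkene.

Compound list
1 | 3,5-dibromo-2-hydroxy-4-methoxybenzaldehyde | O=Cc1cc(Br)c(OC)c(Br)c1O | starting material
2 | 3,5-dibromo-4-methoxy-2-(methoxymethoxy)benzaldehyde | O=Cc1cc(Br)c(OC)c(Br)c1OCOC | intermediate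
3 | [3,5-dibromo-4-methoxy-2-(methoxymethoxy)phenyl]methanol | OCc1cc(Br)c(OC)c(Br)c1OCOC | intermediate
4 | 1,3-dibromo-5-(bromomethyl)-2-methoxy-4-(methoxymethoxy)benzene | BrCc1cc(Br)c(OC)c(Br)c1OCOC | intermediate
5 | 5-methylhex-4-enoic acid | CC(C)=CCCC(=O)O | starting material
6 | (4S)-4-benzyl-1,3-oxazolidin-2-one | O=C1N[C@@H](Cc2ccccc2)CO1 | starting material
7 | 5-methylhex-4-enoic pivalic anhydride (not isolated) | CC(C)=CCCC(=O)OC(=O)C(C)(C)C | intermediate
8 | (4S)-4-benzyl-3-(5-methylhex-4-enoyl)-1,3-oxazolidin-2-one | CC(C)=CCCC(=O)N1[C@@H](Cc2ccccc2)COC1=O | intermediate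
9 | sodium (Z)-enolate of 8 (not isolated) | CC(C)=CC/C=C(\O[Na])N1[C@@H](Cc2ccccc2)COC1=O | intermediate
10 | (4S)-4-benzyl-3-[(2R)-2-{[3,5-dibromo-4-methoxy-2-(methoxymethoxy)phenyl]methyl}-5-methylhex-4-enoyl]-1,3-oxazolidin-2-one | COCOc1c(Br)c(OC)c(Br)cc1C[C@@H](CC=C(C)C)C(=O)N1[C@@H](Cc2ccccc2)COC1=O | intermediate
11 | methyl (2R)-2-{[3,5-dibromo-4-methoxy-2-(methoxymethoxy)phenyl]methyl}-5-methylhex-4-enoate | COCOc1c(Br)c(OC)c(Br)cc1C[C@@H](CC=C(C)C)C(=O)OC | intermediate
12 | (3R)-3-{[3,5-dibromo-4-methoxy-2-(methoxymethoxy)phenyl]methyl}-6-methylhept-5-en-2-one (not isolated) | COCOc1c(Br)c(OC)c(Br)cc1C[C@@H](CC=C(C)C)C(C)=O | intermediate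
13 | (3R)-3-{[3,5-dibromo-4-methoxy-2-(methoxymethoxy)phenyl]methyl}-2,6-dimethylhept-5-en-2-ol | COCOc1c(Br)c(OC)c(Br)cc1C[C@@H](CC=C(C)C)C(C)(C)O | intermediate
14 | lithium alkoxide of the C8–C8a aryne derived from 13 (not isolated) | COCOC1=C(C[C@@H](CC=C(C)C)C(C)(C)O[Li])C#CC(OC)=C1Br | intermediate
15 | [(3R)-6-bromo-7-methoxy-5-(methoxymethoxy)-2,2-dimethyl-3-(3-methylbut-2-en-1-yl)-3,4-dihydro-2H-chromen-8-yl]lithium (not isolated) | COCOc1c(Br)c(OC)c([Li])c2c1C[C@@H](CC=C(C)C)C(C)(C)O2 | intermediate
16 | (3R)-6-bromo-7-methoxy-5-(methoxymethoxy)-2,2-dimethyl-3-(3-methylbut-2-en-1-yl)-3,4-dihydro-2H-chromene | COCOc1c(Br)c(OC)cc2c1C[C@@H](CC=C(C)C)C(C)(C)O2 | intermediate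
17 | 2,4-dihydroxybenzaldehyde | O=Cc1ccc(O)cc1O | starting material
18 | 2,4-bis(methoxymethoxy)benzaldehyde | O=Cc1ccc(OCOC)cc1OCOC | intermediate
19 | diethyl {2-[methoxy(methyl)amino]-2-oxoethyl}phosphonate | CCOP(=O)(CC(=O)N(C)OC)OCC | starting material
20 | (2E)-3-[2,4-bis(methoxymethoxy)phenyl]-N-methoxy-N-methylprop-2-enamide | CON(C)C(=O)/C=C/c1ccc(OCOC)cc1OCOC | intermediate
21 | [(3R)-7-methoxy-5-(methoxymethoxy)-2,2-dimethyl-3-(3-methylbut-2-en-1-yl)-3,4-dihydro-2H-chromen-6-yl]lithium (not isolated) | COCOc1c([Li])c(OC)cc2c1C[C@@H](CC=C(C)C)C(C)(C)O2 | intermediate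
22 | (2E)-3-[2,4-bis(methoxymethoxy)phenyl]-1-[(3R)-7-methoxy-5-(methoxymethoxy)-2,2-dimethyl-3-(3-methylbut-2-en-1-yl)-3,4-dihydro-2H-chromen-6-yl]prop-2-en-1-one | COc1cc2c(c(OCOC)c1C(=O)/C=C/c1ccc(OCOC)cc1OCOC)C[C@@H](CC=C(C)C)C(C)(C)O2 | intermediate
23 | (2E)-3-(2,4-dihydroxyphenyl)-1-[(3R)-5-hydroxy-7-methoxy-2,2-dimethyl-3-(3-methylbut-2-en-1-yl)-3,4-dihydro-2H-chromen-6-yl]prop-2-en-1-one | COc1cc2c(c(O)c1C(=O)/C=C/c1ccc(O)cc1O)C[C@@H](CC=C(C)C)C(C)(C)O2 | target

Total step count: 12
Longest linear sequence: 9 steps (steps 1, 2, 3, 5, 6, 7, 8, 11, 12)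

Steps most likely to fail

Step 8. What may go wrong: capture of the aryne by the amide base or by the prenyl double bond (ene reaction) instead of by the tethered alkoxide, and intermolecular bromine–lithium exchange between the C8 aryllithium and the C6 bromide, which would scramble the halogen pattern. The fallback replaces cine- by ipso-substitution and avoids a free aryne; it sets out from 13. Metalation of C8a–H with lithium 2,2,6,6-tetramethylpiperidide in the presence of ZnCl2 (in situ transmetalation to an arylzinc that does not eliminate bromide; THF, −78 °C) and a quench with I2 should give the C8a-iodinated alcohol F1. Pd-catalysed intramolecular etherification of the tertiary alcohol at the carbon–iodine bond (Pd(OAc)2, 2-(di-tert-butylphosphino)-1,1'-binaphthyl, Cs2CO3, toluene, 80 °C) would close the same O1–C8a bond and give the 6,8-dibromochromane F2. Exhaustive bromine–lithium exchange (t-BuLi, THF, −78 °C) and a methanol quench should give the bromine-free chromane F3. Ortho-lithiation between the OMOM and OMe groups (n-BuLi, TMEDA, THF, 0 °C) then leads to 21, where the route is rejoined in the second stage of step 11.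

Step 12. What may go wrong: during the long acid exposure that the two B-ring acetals need, oxa-Michael closure of the freed C5 hydroxyl onto the enone (chalcone-to-flavanone isomerisation) and Markovnikov addition of HCl or methanol to the prenyl double bond. The fallback uses orthogonal protection with fluoride first; it sets out from 17. Silylation (TBSCl, imidazole, DMF) gives 2,4-bis(tert-butyldimethylsilyloxy)benzaldehyde F4, and olefination with 19 (LiCl, i-Pr2NEt, MeCN) gives the bis-silylated Weinreb amide F5. Addition of 21 (made from 16 as in step 11) should give the mixed MOM/silyl-protected chalcone F6. Buffered fluoride (Bu4NF, AcOH, THF, 0 °C) frees the B-ring phenols to give the C5-MOM chalcone F7. A short treatment with dilute acid (HCl 0.5 M, MeOH, rt) then removes only the chelated, most labile C5 acetal and returns to the route at 23.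

Step 11. What may go wrong: conjugate addition of the doubly ortho-substituted aryllithium to the unsaturated amide, or slow addition followed by protonation of the aryllithium on warming. The fallback makes the ketone first and the enone by condensation; it sets out from 16. Bromine–lithium exchange (n-BuLi, THF, −78 °C) and acylation with N-methoxy-N-methylacetamide should give the 6-acetylchromane F8. Claisen–Schmidt condensation of F8 with 18 (KOH, EtOH/H2O, rt) returns to the route at 22.

Further compounds
F1 | step 8 | (3R)-3-{[3,5-dibromo-2-iodo-4-methoxy-6-(methoxymethoxy)phenyl]methyl}-2,6-dimethylhept-5-en-2-ol | COCOc1c(Br)c(OC)c(Br)c(I)c1C[C@@H](CC=C(C)C)C(C)(C)O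
F2 | step 8 | (3R)-6,8-dibromo-7-methoxy-5-(methoxymethoxy)-2,2-dimethyl-3-(3-methylbut-2-en-1-yl)-3,4-dihydro-2H-chromene | COCOc1c(Br)c(OC)c(Br)c2c1C[C@@H](CC=C(C)C)C(C)(C)O2
F3 | step 8 | (3R)-7-methoxy-5-(methoxymethoxy)-2,2-dimethyl-3-(3-methylbut-2-en-1-yl)-3,4-dihydro-2H-chromene | COCOc1cc(OC)cc2c1C[C@@H](CC=C(C)C)C(C)(C)O2
F4 | step 12 | 2,4-bis{[tert-butyl(dimethyl)silyl]oxy}benzaldehyde | O=Cc1ccc(O[Si](C)(C)C(C)(C)C)cc1O[Si](C)(C)C(C)(C)C
F5 | step 12 | (2E)-3-(2,4-bis{[tert-butyl(dimethyl)silyl]oxy}phenyl)-N-methoxy-N-methylprop-2-enamide | CON(C)C(=O)/C=C/c1ccc(O[Si](C)(C)C(C)(C)C)cc1O[Si](C)(C)C(C)(C)C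
F6 | step 12 | (2E)-3-(2,4-bis{[tert-butyl(dimethyl)silyl]oxy}phenyl)-1-[(3R)-7-methoxy-5-(methoxymethoxy)-2,2-dimethyl-3-(3-methylbut-2-en-1-yl)-3,4-dihydro-2H-chromen-6-yl]prop-2-en-1-one | COc1cc2c(c(OCOC)c1C(=O)/C=C/c1ccc(O[Si](C)(C)C(C)(C)C)cc1O[Si](C)(C)C(C)(C)C)C[C@@H](CC=C(C)C)C(C)(C)O2
F7 | step 12 | (2E)-3-(2,4-dihydroxyphenyl)-1-[(3R)-7-methoxy-5-(methoxymethoxy)-2,2-dimethyl-3-(3-methylbut-2-en-1-yl)-3,4-dihydro-2H-chromen-6-yl]prop-2-en-1-one | COc1cc2c(c(OCOC)c1C(=O)/C=C/c1ccc(O)cc1O)C[C@@H](CC=C(C)C)C(C)(C)O2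
F8 | step 11 | 1-[(3R)-7-methoxy-5-(methoxymethoxy)-2,2-dimethyl-3-(3-methylbut-2-en-1-yl)-3,4-dihydro-2H-chromen-6-yl]ethan-1-one | COc1cc2c(c(OCOC)c1C(C)=O)C[C@@H](CC=C(C)C)C(C)(C)O2
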